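Ring B (C5–C10) is built onto an enantiopure ring A as a 5,7-diene, the way light closes previtamin D. The target's ring B holds one alkene, C7=C8, beside a quaternary C10 whose methyl is cis to C11: what a C5=C10/C6=C7/C8=C9 triene leaves after 6π closure and 5,6-reduction. So a ring-A enal (C6 as CHO on the C5=C10 alkene, C3–O and the C4 CH2O locked as an acetonide) meets the C7–C8(CH3)–C9–C11 phosphonate: olefination makes C6–C7, and irradiation of the open-chain trienoate formed closes C9–C10, setting C9, C10 and the C7=C8 alkene in one flask. Dissolving-metal reduction sets H-5; umbelliferone enters late.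

Key step: step 7

Remark: drimane numbering is used for all bicyclic compounds (decalin C1–C10, fusion C5/C10, C11 on C9, methyl C12 on C8, methyl C15 on C10; "C4 CH2O" is the oxygenated carbon on C4); (R)-BINAP is assumed to give the 3R carbinol in step 2, as it does with acyclic β-hydroxy ketones.

Step 1
Reactants: 1 2-methylcyclohexane-1,3-dione
Product: 2 2-(hydroxymethyl)-2-methylcyclohexane-1,3-dione
Conditions: CH2O (37% aq.), Et3N (cat.), H2O, rt
Reagents that add atoms: formaldehyde C=O
Why: Aldol-type hydroxymethylation of the acidic C2–H of the 1,3-dione gives the quaternary but still prochiral carbon (the later C4) with both carbonyl arms equivalent.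

Step 2
Reactants: 2 2-(hydroxymethyl)-2-methylcyclohexane-1,3-dione
Product: 3 (2S,3R)-3-hydroxy-2-(hydroxymethyl)-2-methylcyclohexan-1-one (OH trans to CH2OH)
Conditions: RuCl2[(R)-BINAP](dmf)n (0.5 mol%), H2 (50 atm), MeOH, 30 °C, stopped at one equivalent of H2
Reagents that add atoms: none
Why: Hydroxyl-directed Noyori asymmetric hydrogenation used as a desymmetrisation: ruthenium chelated by the CH2OH oxygen and one carbonyl should deliver hydride to the carbonyl face on the side of the CH2OH arm, so the new C3–OH is trans to CH2OH, while the ligand should choose between the two enantiotopic carbonyls so that C3 is R and C4 therefore S.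

Step 3
Reactants: 3 (2S,3R)-3-hydroxy-2-(hydroxymethyl)-2-methylcyclohexan-1-one
Product: 4 (4aS,8aR)-2,2,4a-trimethylhexahydro-4H-benzo[d][1,3]dioxin-5-one (trans-fused acetonide)
Conditions: Me2C(OMe)2, PPTS (cat.), acetone, rt
Reagents that add atoms: 2,2-dimethoxypropane COC(C)(C)OC
Why: Acetonide formation on the trans-diequatorial 1,3-diol gives a trans-fused 1,3-dioxane that locks ring A with the C4 methyl axial; no stereocentre changes.

Step 4
Reactants: 4 (4aS,8aR)-2,2,4a-trimethylhexahydro-4H-benzo[d][1,3]dioxin-5-one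
Product: 5 (4aS,8aR)-2,2,4a,6-tetramethylhexahydro-4H-benzo[d][1,3]dioxin-5-one (both C6 epimers)
Conditions: LiN(i-Pr)2, THF, −78 °C; MeI, −78 to 0 °C
Reagents that add atoms: iodomethane CI
Why: Enolate alkylation is regiospecific because C10 is the only enolisable α-carbon (C4 is quaternary); the new centre is left unassigned since it becomes sp2 in step 5.

Step 5
Reactants: 5 (4aS,8aR)-2,2,4a,6-tetramethylhexahydro-4H-benzo[d][1,3]dioxin-5-one
Product: 6 (4aS,8aR)-2,2,4a,6-tetramethyl-4a,7,8,8a-tetrahydro-4H-benzo[d][1,3]dioxin-5-yl trifluoromethanesulfonate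
Conditions: KN(SiMe3)2, THF, −78 to 0 °C; PhNTf2
Reagents that add atoms: N-phenylbis(trifluoromethanesulfonimide) O=S(=O)(N(c1ccccc1)S(=O)(=O)C(F)(F)F)C(F)(F)F
Why: O-triflation of the only possible enolate gives the tetrasubstituted C5=C10 enol triflate regiospecifically.

Step 6
Reactants: 6 (4aS,8aR)-2,2,4a,6-tetramethyl-4a,7,8,8a-tetrahydro-4H-benzo[d][1,3]dioxin-5-yl trifluoromethanesulfonate
Product: 7 (4aS,8aR)-2,2,4a,6-tetramethyl-4a,7,8,8a-tetrahydro-4H-benzo[d][1,3]dioxine-5-carbaldehyde
Conditions: Pd(PPh3)4 (5 mol%), CO (3 atm), Bu3SnH (slow addition), LiCl, THF, 50 °C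
Reagents that add atoms: carbon monoxide [C-]#[O+]
Why: Stille-type palladium-catalysed formylation of a vinyl triflate (oxidative addition, CO insertion, hydride transfer from tin) brings in C6 as the aldehyde of a β-cyclocitral-like enal.

Step 7
Reactants: 7 (4aS,8aR)-2,2,4a,6-tetramethyl-4a,7,8,8a-tetrahydro-4H-benzo[d][1,3]dioxine-5-carbaldehyde; 8 ethyl (E)-4-(diethoxyphosphoryl)-3-methylbut-2-enoate
Product: 11 acetonide of ethyl (3R,4S,9R,10S)-3-hydroxy-4-(hydroxymethyl)drima-5,7-dien-11-oate, via (2E,4E)-trienoate 9 (not isolated), via (2E,4Z)-trienoate 10 (not isolated)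
Conditions: NaH, THF, 0 °C to rt; then hν (350 nm, Pyrex), degassed THF, −10 °C
Reagents that add atoms: none
Why: Horner–Wadsworth–Emmons olefination of the hindered enal (as with β-cyclocitral) forms C6=C7 and gives trienoate 9; at 350 nm, where only the trienoate absorbs, 9 and its 4Z isomer 10 interconvert and the cZc conformer of 10 closes C9–C10 by photochemical conrotatory 6π-electrocyclisation, the closest known reaction being the ring closure of previtamin D to provitamin D and lumisterol. Ring B is closed in the 6π-electrocyclic mode to a cyclohexa-1,3-diene, so C6–C7 ends as a single bond and the alkenes sit at C5=C6 and C7=C8. Conrotation places the "outside" ester on C9 cis to the "inside" methyl on C10, the C9/C10 relationship of the target, and every geometric isomer of the trienoate is fed into this one channel by the light. The face of C10 is controlled by the pseudo-axial C4 methyl of the trans-fused acetonide, so C9 should bond anti to it and push C15 syn-axial to that methyl. The step needs E/Z funnelling, no ring re-opening and no thermal disrotatory closure (which would give the C9 epimer); long-wavelength light, a product transparent at 350 nm and the low temperature should secure these. Oxygen is excluded because 5,7-dienes add singlet oxygen.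

Step 8
Reactants: 11 acetonide of ethyl (3R,4S,9R,10S)-3-hydroxy-4-(hydroxymethyl)drima-5,7-dien-11-oate
Product: 12 acetonide of (3R,4S,9R,10S)-4-(hydroxymethyl)drima-5,7-diene-3,11-diol (free C11–OH)
Conditions: LiAlH4, Et2O, 0 °C
Reagents that add atoms: none
Why: Hydride reduction of the ester gives the primary C11 alcohol; the unconjugated diene and the acetonide are inert and C9 is not epimerised under these non-equilibrating conditions.

Step 9
Reactants: 12 acetonide of (3R,4S,9R,10S)-4-(hydroxymethyl)drima-5,7-diene-3,11-diol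
Product: 13 acetonide of (3R,4S,5S,9R,10R)-4-(hydroxymethyl)drim-7-ene-3,11-diol (free C11–OH)
Conditions: Li, NH3(l), THF, t-BuOH (2 equiv), −78 to −33 °C; then NH4Cl
Reagents that add atoms: none
Why: Birch-type dissolving-metal reduction of the conjugated diene (as ergosterol to 5-dihydroergosterol) should protonate C5 anti to the axial C4 and C10 methyls, giving the trans ring fusion, and then the C6–C7–C8 allyl anion at its less substituted end C6, which leaves the C7=C8 alkene.

Step 10
Reactants: 13 acetonide of (3R,4S,5S,9R,10R)-4-(hydroxymethyl)drim-7-ene-3,11-diol; 14 umbelliferone (7-hydroxycoumarin)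
Product: 15 7-O-(drim-7-en-11-yl) ether of umbelliferone with the 3-OH and C4 CH2OH as acetonide (3R,4S,5S,9R,10R)
Conditions: PPh3, DIAD, THF, 0 °C to rt
Reagents that add atoms: none
Why: Mitsunobu etherification joins the acidic phenol to the activated primary C11 alcohol by SN2 displacement at a carbon that is not a stereocentre.

Step 11
Reactants: 15 acetonide-protected umbelliferyl ether
Product: 16 CNP0298598.3, 7-{[(3R,4S,5S,9R,10R)-3-hydroxy-4-(hydroxymethyl)drim-7-en-11-yl]oxy}coumarin
Conditions: AcOH–H2O (4:1), 40 °C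
Reagents that add atoms: none
Why: Acid hydrolysis of the isopropylidene acetal frees the equatorial C3–OH and the C4 CH2OH; the homoallylic aryl ether, the coumarin and the trisubstituted alkene should tolerate aqueous acetic acid.

Compound list
1 | 2-methylcyclohexane-1,3-dione | CC1C(=O)CCCC1=O | starting material
2 | 2-(hydroxymethyl)-2-methylcyclohexane-1,3-dione | CC1(CO)C(=O)CCCC1=O | intermediate
3 | (2S,3R)-3-hydroxy-2-(hydroxymethyl)-2-methylcyclohexan-1-one | O=C1[C@@](C)(CO)[C@H](O)CCC1 | intermediate
4 | (4aS,8aR)-2,2,4a-trimethylhexahydro-4H-benzo[d][1,3]dioxin-5-one | O=C1[C@@]2(C)COC(C)(C)O[C@@H]2CCC1 | intermediate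
5 | (4aS,8aR)-2,2,4a,6-tetramethylhexahydro-4H-benzo[d][1,3]dioxin-5-one, C6 epimers | O=C1[C@@]2(C)COC(C)(C)O[C@@H]2CCC1C | intermediate
6 | (4aS,8aR)-2,2,4a,6-tetramethyl-4a,7,8,8a-tetrahydro-4H-benzo[d][1,3]dioxin-5-yl trifluoromethanesulfonate | CC1=C(OS(=O)(=O)C(F)(F)F)[C@@]2(C)COC(C)(C)O[C@@H]2CC1 | intermediate
7 | (4aS,8aR)-2,2,4a,6-tetramethyl-4a,7,8,8a-tetrahydro-4H-benzo[d][1,3]dioxine-5-carbaldehyde | CC1=C(C=O)[C@@]2(C)COC(C)(C)O[C@@H]2CC1 | intermediate
8 | ethyl (E)-4-(diethoxyphosphoryl)-3-methylbut-2-enoate (triethyl 3-methyl-4-phosphonocrotonate) | CCOC(=O)/C=C(\C)CP(=O)(OCC)OCC | starting material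
9 | ethyl (2E,4E)-3-methyl-5-[(4aS,8aR)-2,2,4a,6-tetramethyl-4a,7,8,8a-tetrahydro-4H-benzo[d][1,3]dioxin-5-yl]penta-2,4-dienoate | CCOC(=O)/C=C(C)/C=C/C1=C(C)CC[C@H]2OC(C)(C)OC[C@]12C | intermediate
10 | ethyl (2E,4Z)-3-methyl-5-[(4aS,8aR)-2,2,4a,6-tetramethyl-4a,7,8,8a-tetrahydro-4H-benzo[d][1,3]dioxin-5-yl]penta-2,4-dienoate | CCOC(=O)/C=C(C)/C=C\C1=C(C)CC[C@H]2OC(C)(C)OC[C@]12C | intermediate
11 | acetonide (O-3 to C4 CH2O) of ethyl (3R,4S,9R,10S)-3-hydroxy-4-(hydroxymethyl)drima-5,7-dien-11-oate | CCOC(=O)[C@@H]1C(C)=CC=C2[C@@]3(C)COC(C)(C)O[C@@H]3CC[C@@]12C | intermediate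
12 | acetonide of (3R,4S,9R,10S)-4-(hydroxymethyl)drima-5,7-diene-3,11-diol | OC[C@@H]1C(C)=CC=C2[C@@]3(C)COC(C)(C)O[C@@H]3CC[C@@]12C | intermediate
13 | acetonide of (3R,4S,5S,9R,10R)-4-(hydroxymethyl)drim-7-ene-3,11-diol | OC[C@@H]1C(C)=CC[C@@H]2[C@@]3(C)COC(C)(C)O[C@@H]3CC[C@@]12C | intermediate
14 | umbelliferone (7-hydroxy-2H-chromen-2-one) | Oc1ccc2ccc(=O)oc2c1 | starting material
15 | acetonide of 7-{[(3R,4S,5S,9R,10R)-3-hydroxy-4-(hydroxymethyl)drim-7-en-11-yl]oxy}coumarin | CC1=CC[C@@H]2[C@@]3(C)COC(C)(C)O[C@@H]3CC[C@@]2(C)[C@@H]1COc1ccc2ccc(=O)oc2c1 | intermediate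
16 | CNP0298598.3, 7-{[(3R,4S,5S,9R,10R)-3-hydroxy-4-(hydroxymethyl)drim-7-en-11-yl]oxy}coumarin | CC1=CC[C@@H]2[C@@](C)(CO)[C@H](O)CC[C@@]2(C)[C@@H]1COc1ccc2ccc(=O)oc2c1 | target

Total step count: 11. Longest linear sequence: 11 steps (1 to 16); 8 and 14 are bought.

Steps most likely to fail

Step 7. The photochemical partition may be poor: E/Z isomerisation, hydrogen shifts and photodeconjugation of the enoate may outrun ring closure, and the facial selectivity at C10 may be low. The fallback is thermal and stepwise and sets out from aldehyde 7 and phosphonate 8. The olefination is worked up and trienoate 9 isolated. Fluorenone-sensitised irradiation (λ > 400 nm) should take it to the hindered 4Z isomer 10, which on warming in toluene (80 °C) should undergo thermal disrotatory 6π-electrocyclisation to the C9-epimeric diene ester F1 (ester trans to the C10 methyl). NaOEt in EtOH should then move the diene into conjugation with the ester, giving the conjugated 6,8-dienoate F2; this sets H-5 anti to the C10 methyl under equilibrating conditions and erases the wrong C9 centre. Li/NH3 with one equivalent of t-BuOH (1,6-reduction of the dienoate, then kinetic protonation of the ester enolate at C9 anti to the C10 methyl) should give the drim-7-en-11-oate F3. LiAlH4 reduction of F3 rejoins the route at alcohol 13.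

Step 2. Over-reduction of the second carbonyl and weak discrimination between the two enantiotopic carbonyl groups may erode yield and enantiopurity. The fallback sets out from dione 2. Evans–Saksena reduction with Me4NBH(OAc)3 (AcOH–MeCN, −20 °C; internal hydride delivery from the boron ester of the CH2OH group) should give the racemic trans-diol, that is 3 together with its enantiomer (2R,3S)-3-hydroxy-2-(hydroxymethyl)-2-methylcyclohexan-1-one F4. Lipase-catalysed acetylation (Amano lipase PS, vinyl acetate) then serves as a kinetic resolution: F4 is taken as the faster-reacting enantiomer and is removed as its primary acetate F5, while unreacted 3 returns to the route.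

Step 10. SN2 displacement at C11, a primary carbon flanked by the tertiary C9 and the quaternary C10, may be so slow that the activated alcohol eliminates or is recovered. The fallback sets out from alcohol 13 and umbelliferone 14 and makes the aryl–oxygen bond instead. Umbelliferone is converted (Tf2O, pyridine, CH2Cl2, 0 °C) into 2-oxo-2H-chromen-7-yl trifluoromethanesulfonate F6. Palladium-catalysed C–O cross-coupling of 13 with F6 (Pd2(dba)3, t-BuBrettPhos, Cs2CO3, toluene, 80 °C) needs no substitution at C11 and comes back to the route at 15.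

Further compounds
F1 | step 7 | acetonide of ethyl (3R,4S,9S,10S)-3-hydroxy-4-(hydroxymethyl)drima-5,7-dien-11-oate (C9 epimer of 11) | CCOC(=O)[C@H]1C(C)=CC=C2[C@@]3(C)COC(C)(C)O[C@@H]3CC[C@@]12C
F2 | step 7 | acetonide of ethyl (3R,4S,5S,10R)-3-hydroxy-4-(hydroxymethyl)drima-6,8-dien-11-oate | CCOC(=O)C1=C(C)C=C[C@@H]2[C@@]3(C)COC(C)(C)O[C@@H]3CC[C@@]12C
F3 | step 7 | acetonide of ethyl (3R,4S,5S,9R,10R)-3-hydroxy-4-(hydroxymethyl)drim-7-en-11-oate | CCOC(=O)[C@@H]1C(C)=CC[C@@H]2[C@@]3(C)COC(C)(C)O[C@@H]3CC[C@@]12C
F4 | step 2 | (2R,3S)-3-hydroxy-2-(hydroxymethyl)-2-methylcyclohexan-1-one | O=C1[C@](C)(CO)[C@@H](O)CCC1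
F5 | step 2 | [(1R,2S)-2-hydroxy-1-methyl-6-oxocyclohexyl]methyl acetate | O=C1[C@](C)(COC(C)=O)[C@@H](O)CCC1
F6 | step 10 | 2-oxo-2H-chromen-7-yl trifluoromethanesulfonate | O=c1ccc2ccc(OS(=O)(=O)C(F)(F)F)cc2o1
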